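(The numbers are assumed; the rest is arithmetic.)

The substrate peak still standing at 4.0 d is the part of the charge that the catalyst did not turn, so I ask how much catalyst time each substrate molecule gets.

    substrate + free catalyst ⇌ catalyst intermediate A (K1 = 18 M⁻¹, k1 = 10000 M⁻¹ h⁻¹)
    reagent + catalyst intermediate A → catalyst intermediate B (k2 = 2400 M⁻¹ h⁻¹)
    catalyst intermediate B → catalyst intermediate C (k3 = 9.6 h⁻¹)
    catalyst intermediate C → released group + catalyst intermediate D (k4 = 24 h⁻¹)
    catalyst intermediate D → free catalyst + target (k5 = 9.3 h⁻¹)
    target + free catalyst ⇌ isomer of the product + free catalyst, rate k6*[free catalyst]*[target] forward; the back reaction follows from the equilibrium constant (K6 = 1.4, k6 = 27 M⁻¹ h⁻¹)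

| flask | substrate | reagent | free catalyst | time | remark |
|---|---|---|---|---|---|
| spring | 10 mM | 25.0 mM | 50 µM | 4.0 d | everything together at the start |
| noon | 10 mM (fed, over 3.0 d) | 25.0 mM | 50 µM | 4.0 d | all else is in the flask from the start; the feed brings no volume worth counting |
| dawn | 10 mM | 25.0 mM (fed, over 3.0 d) | 50 µM | 4.0 d | all else is in the flask from the start; the feed brings no volume worth counting |

- which flask leads in amount of target, in percent of the substrate charged ("all alike" within 1.5 percentage points) (spring / noon / dawn / all alike)
- how much target is there at the end, in percent of the substrate charged: spring
- how much target is there at the end, in percent of the substrate charged: noon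
- how much target is there at the end, in percent of the substrate charged: dawn

Substrate is the limiting reagent, and each turn of the cycle takes one substrate and one reagent. My quantity is the time budget, the catalyst charge times the run time per substrate charged: 0.480 h. The fraction turned is this budget divided by the mean cycle time. With the catalyst forms steady, the cycle time is 0.253 h for the three first-order steps, plus a wait for reagent, a wait for substrate, and a wait that grows as the product of both levels shrinks. That last wait exists since catalyst intermediate A falls back faster than reagent takes it.

For spring, my first way takes the levels with half the charge turned. The cycle time is then 0.526 h, which gives 91.3%.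

My second way divides the reagent rate by the substrate rate. The ratio is one, so time drops out, and the reagent level follows from the fraction turned. Summing cycle times over that fraction, spring needs 0.424 h of budget to reach 80.0%. The remainder, spent at the cycle time of that point, 1.01 h, brings it to 85.6%. The ways part, and the first cheats: the mean cycle of the second way, 0.561 h, is longer than the midpoint value.

Target's half-life by step 6 alone, 21 d, is long against the run. With free catalyst near 47.8% of its charge, the forward step takes about 2.65%, so spring ends at 82.9%.

For the fed flasks I take one state, with a quarter of the substrate charge turned: the fed partner stands at half its charge less that amount, the other partner at its full charge less that amount. This single state is rough. Noon gets 66.4% before isomer, and for dawn I hold the figure of this state as a rough ceiling, 77.8%. I rank spring first.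

The forecast gives spring the lead, with 81.2% for spring, 68.2% for noon and 69.7% for dawn, on the ground that in spring “both partners are high from the start”.

The flasks give spring first, at 81.2%, then dawn at 69.7% and noon at 68.1%. Spring keeps 15.0% of its substrate, against the 14.4% of my second way. Dividing the budget by the fraction turned, read from released group, gives a mean cycle of 0.565 h in spring and 0.683 h in noon.

Take noon with 0.012 mM of free catalyst. Its budget is 0.115 h, and with little turned the levels are reagent at its charge and substrate at half, so I expect 24.2% turned. That flask gives 22.3% target.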